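**Strategy.** The bicycle is cut at C4–C5 and C6–C7. The C4 carbinol–C5–C6 carbonyl array of ring A and the C6–C7–C8=C9 β,γ-unsaturated ketone of ring B are both drawn from one spiro[2.5]octane α-diazo ketone. In a single operation loss of N2 contracts the cyclohexanone to ring A (C4 moves from C6 to C5), and the ketene so formed undergoes a [3,3] shift with the cis isopropenyl group that opens the cyclopropane into ring B. The precursor is a 4-diazospiro[2.5]octan-5-one with a C4 triethylsilyloxy/isopropyl centre and an isopropenyl group cis to the diazo carbon; it is built by asymmetric epoxidation, carbonyl-ene cyclisation and lactone-tethered cyclopropanation.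

Key step: step 13

Remark on numbering: target numbering is used for every intermediate (C1 methyl-bearing fusion carbon, C2/C3 ring A methylenes, C4 isopropyl carbinol, C5 fusion CH, C6 acyloxy carbon, C7 methylene, C8(Me)=C9, C10 methylene); in the spiro compounds C9 and C10 are the cyclopropane CH and CH2.

Assumption: the ene cyclisation of step 6 is taken to give the C6 epimer drawn (hydroxyl trans to silyloxy); the other epimer would give the other cis-cyclopropane diastereomer of 17, which converges on the same 19.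

Step 1
Reactants: 1 prop-2-yn-1-ol; 2 isopropylmagnesium chloride
Product: 3 3-methyl-2-methylidenebutan-1-ol
Conditions: 2 (3 equiv), CuI (10 mol%), Et2O, 0 °C → reflux; aq. NH4Cl
Reagents that add atoms: none
Why: Copper-catalysed carbomagnesiation of the propargylic magnesium alkoxide puts the isopropyl group on the internal alkyne carbon (magnesium chelated at the terminus), so protonation should give the 2-substituted allylic alcohol.

Step 2
Reactants: 3 3-methyl-2-methylidenebutan-1-ol
Product: 4 [(2R)-2-(propan-2-yl)oxiran-2-yl]methanol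
Conditions: Ti(OiPr)4 (10 mol%), D-(−)-diisopropyl tartrate (12 mol%), t-BuOOH, 4 Å MS, CH2Cl2, −20 °C
Reagents that add atoms: tert-butyl hydroperoxide CC(C)(C)OO
Why: Sharpless asymmetric epoxidation; the D-(−)-tartrate complex should deliver oxygen to the alkene face that gives the (R)-epoxide, and this sets the C4 configuration of the target.

Step 3
Reactants: 4 [(2R)-2-(propan-2-yl)oxiran-2-yl]methanol; 5 (2-methylprop-2-en-1-yl)magnesium chloride
Product: 6 (2R)-5-methyl-2-(propan-2-yl)hex-5-ene-1,2-diol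
Conditions: 5 (3 equiv), CuI (10 mol%), THF, −30 → 0 °C; aq. NH4Cl
Reagents that add atoms: none
Why: Copper-catalysed SN2 opening of the 2,2-disubstituted epoxide at its CH2 terminus (C3) by the allylic Grignard reagent leaves the C4–O bond untouched, so the tertiary carbinol keeps its configuration (Payne equilibration of this epoxy alcohol is degenerate).

Step 4
Reactants: 6 (2R)-5-methyl-2-(propan-2-yl)hex-5-ene-1,2-diol
Product: 7 (2R)-5-methyl-2-(propan-2-yl)-1,2-bis[(triethylsilyl)oxy]hex-5-ene
Conditions: Et3SiOTf (2.5 equiv), 2,6-lutidine, CH2Cl2, −78 → 0 °C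
Reagents that add atoms: triethylsilyl trifluoromethanesulfonate CC[Si](CC)(CC)OS(=O)(=O)C(F)(F)F
Why: Silyl triflate silylation should cover both the primary and the hindered tertiary hydroxyl.

Step 5
Reactants: 7 (2R)-5-methyl-2-(propan-2-yl)-1,2-bis[(triethylsilyl)oxy]hex-5-ene
Product: 8 (2R)-5-methyl-2-(propan-2-yl)-2-[(triethylsilyl)oxy]hex-5-enal
Conditions: (COCl)2, DMSO, CH2Cl2, −78 → −40 °C; Et3N, → 0 °C
Reagents that add atoms: none
Why: Swern oxidation applied directly to the bis-silyl ether: only the primary triethylsilyl ether is cleaved by the chlorosulfonium salt and oxidised, giving the non-enolisable α-silyloxy aldehyde while the tertiary silyl ether stays.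

Step 6
Reactants: 8 (2R)-5-methyl-2-(propan-2-yl)-2-[(triethylsilyl)oxy]hex-5-enal
Product: 9 (1S,2R)-5-methylidene-2-(propan-2-yl)-2-[(triethylsilyl)oxy]cyclohexan-1-ol
Conditions: Me2AlCl (1.5 equiv), CH2Cl2, −78 → 0 °C
Reagents that add atoms: none
Why: Intramolecular carbonyl-ene reaction (type 2, tether on the internal alkene carbon): the CH2 terminus (C5) adds to the aldehyde and a methyl hydrogen passes to oxygen, giving the exocyclic C1=C10 methylene; a chair transition state with axial oxygen and equatorial isopropyl should place the C6 hydroxyl trans to the silyloxy group.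

Step 7
Reactants: 9 (1S,2R)-5-methylidene-2-(propan-2-yl)-2-[(triethylsilyl)oxy]cyclohexan-1-ol
Product: 11 (1S,2R)-5-methylidene-2-(propan-2-yl)-2-[(triethylsilyl)oxy]cyclohexyl 2-diazoacetate, via tosylhydrazone ester 10 (not isolated)
Conditions: TsNHN=CHCOCl, PhNMe2, CH2Cl2, 0 °C; then Et3N, 0 °C → rt
Reagents that add atoms: glyoxylic acid chloride 4-toluenesulfonylhydrazone Cc1ccc(cc1)S(=O)(=O)N/N=C/C(=O)Cl
Why: O-acylation by the acid chloride followed by base-induced loss of sulfinate from the tosylhydrazone (Bamford–Stevens type) should give the diazoacetate without touching a stereocentre.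

Step 8
Reactants: 11 (1S,2R)-5-methylidene-2-(propan-2-yl)-2-[(triethylsilyl)oxy]cyclohexyl 2-diazoacetate
Product: 12 9-(propan-2-yl)-9-[(triethylsilyl)oxy]-2-oxatricyclo[4.3.1.0(4,6)]decan-3-one
Conditions: Cu(acac)2 (5 mol%), PhMe, 110 °C, slow addition
Reagents that add atoms: none
Why: Copper-carbenoid intramolecular cyclopropanation of a homoallylic diazoacetate: the axial ester delivers the carbene carbon (C9) to the exocyclic C1=C10 alkene from the C6–O face, and the six-membered lactone that forms forces the carbonyl carbon C8 on C9 to be cis to C5 on C1.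

Step 9
Reactants: 12 9-(propan-2-yl)-9-[(triethylsilyl)oxy]-2-oxatricyclo[4.3.1.0(4,6)]decan-3-one
Product: 13 1-[(1R,3R,5S,6R)-5-hydroxy-6-(propan-2-yl)-6-[(triethylsilyl)oxy]spiro[2.5]octan-1-yl]ethan-1-one
Conditions: MeLi (1.1 equiv), THF, −78 °C; aq. NH4Cl
Reagents that add atoms: methyllithium [Li]C
Why: Mono-addition of methyllithium to the δ-lactone should stop at the lithium hemiketal alkoxide, which on work-up gives the methyl ketone (in equilibrium with its bridged lactol) with the acetyl group still cis to C5.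

Step 10
Reactants: 13 1-[(1R,3R,5S,6R)-5-hydroxy-6-(propan-2-yl)-6-[(triethylsilyl)oxy]spiro[2.5]octan-1-yl]ethan-1-one
Product: 14 (1S,3R,5S,6R)-1-(prop-1-en-2-yl)-6-(propan-2-yl)-6-[(triethylsilyl)oxy]spiro[2.5]octan-5-ol
Conditions: Ph3PCH3Br, KOt-Bu (3 equiv each), THF, 0 → 60 °C
Reagents that add atoms: methyltriphenylphosphonium bromide C[P+](c1ccccc1)(c1ccccc1)c1ccccc1.[Br-]
Why: Wittig methylenation of the methyl ketone (the lactol reacts through its open form) installs the isopropenyl group; enolisation toward the cyclopropane is disfavoured, so the cis relationship to C5 should be kept.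

Step 11
Reactants: 14 (1S,3R,5S,6R)-1-(prop-1-en-2-yl)-6-(propan-2-yl)-6-[(triethylsilyl)oxy]spiro[2.5]octan-5-ol
Product: 15 (1S,3R,6R)-1-(prop-1-en-2-yl)-6-(propan-2-yl)-6-[(triethylsilyl)oxy]spiro[2.5]octan-5-one
Conditions: Dess–Martin periodinane, NaHCO3, CH2Cl2, 0 °C → rt
Reagents that add atoms: none
Why: Dess–Martin oxidation of the secondary alcohol gives the ketone, whose only enolisable position is C5.

Step 12
Reactants: 15 (1S,3R,6R)-1-(prop-1-en-2-yl)-6-(propan-2-yl)-6-[(triethylsilyl)oxy]spiro[2.5]octan-5-one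
Product: 17 (1S,3S,6R)-4-diazo-1-(prop-1-en-2-yl)-6-(propan-2-yl)-6-[(triethylsilyl)oxy]spiro[2.5]octan-5-one, via α-trifluoroacetyl ketone 16 (not isolated)
Conditions: LiN(SiMe3)2, THF, −78 °C; CF3CO2CH2CF3; then MsN3, Et3N, H2O (1 equiv), MeCN, rt
Reagents that add atoms: methanesulfonyl azide CS(=O)(=O)N=[N+]=[N-]; 2,2,2-trifluoroethyl trifluoroacetate O=C(OCC(F)(F)F)C(F)(F)F
Why: Detrifluoroacetylative diazo transfer: the C5 lithium enolate (the only one possible, C4 being quaternary) is C-trifluoroacetylated, and the 1,3-diketone then takes up the diazo group with loss of the trifluoroacetyl group.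

Step 13
Reactants: 17 (1S,3S,6R)-4-diazo-1-(prop-1-en-2-yl)-6-(propan-2-yl)-6-[(triethylsilyl)oxy]spiro[2.5]octan-5-one
Product: 19 (3R)-6-methyl-3-(propan-2-yl)-3-[(triethylsilyl)oxy]-2,3,5,8-tetrahydroazulen-4(1H)-one, via ring-contracted ketene 18 (not isolated)
Conditions: hν (440–450 nm LEDs), PhMe (0.01 M, degassed), 25 °C; then 60 °C
Reagents that add atoms: none
Why: Excitation of the diazo ketone, which the ring locks s-Z, expels N2 with concerted 1,2-shift of C4 from C6 to C5 (Wolff rearrangement, retention at C4), so cyclopentane ring A closes by ring contraction and C6 becomes the carbonyl carbon of exocyclic ketene 18. The ketene C5=C6 bond and the cis isopropenyl group then behave as a cis-divinylcyclopropane: a boat [3,3] sigmatropic shift forms C6–C7, cleaves the strained C1–C9 bond and closes cycloheptadienone ring B by ring expansion. The closest known chemistry is the tandem Wolff rearrangement/ketene–vinylcyclopropane Cope rearrangement of cis-2-vinylcyclopropyl diazo ketones, combined with the photochemical ring contraction of 2-diazocycloalkanones. No stereocentre is created: C4 keeps its configuration and C1 and C9 become sp2. The step needs rearrangement to win over carbene insertion or 1,2-hydrogen shifts and needs the ketene to reach the alkene; both carbons flanking the diazo ketone (C1, C4) are quaternary, the lactone-derived cis geometry holds the isopropenyl group over the ketene, and the silyl ether and aprotic medium keep the ketene from being trapped. Visible light is chosen so that the dienone product is not excited.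

Step 14
Reactants: 19 (3R)-6-methyl-3-(propan-2-yl)-3-[(triethylsilyl)oxy]-2,3,5,8-tetrahydroazulen-4(1H)-one
Product: 20 (3R)-3-hydroxy-6-methyl-3-(propan-2-yl)-2,3,5,8-tetrahydroazulen-4(1H)-one
Conditions: HF·pyridine, pyridine, THF, 0 °C → rt
Reagents that add atoms: none
Why: Buffered fluoride cleavage of the tertiary silyl ether under non-basic conditions should leave the C8=C9 alkene unconjugated; the α-(hydroxyalkyl) enone has no retro-aldol path because C5 is vinylic.

Step 15
Reactants: 20 (3R)-3-hydroxy-6-methyl-3-(propan-2-yl)-2,3,5,8-tetrahydroazulen-4(1H)-one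
Product: 22 (3R,3aR,8aR)-3-hydroxy-6,8a-dimethyl-3-(propan-2-yl)-2,3,3a,5,8,8a-hexahydroazulen-4(1H)-one, via magnesium enolate 21 (not isolated)
Conditions: MeMgBr (4 equiv), CuBr·SMe2 (30 mol%), THF–Me2S, −40 → −10 °C; then AcOH, −78 °C
Reagents that add atoms: methylmagnesium bromide C[Mg]Br
Why: Copper-catalysed conjugate addition to the β,β-disubstituted enone: the C4 magnesium alkoxide and the α-face isopropyl group both steer methyl to the β face of C1, and protonation of the O4–Mg–O6 chelated enolate 21 anti to the alkoxide (C6 held syn to O4, away from isopropyl) should give the trans-fused ketol, which is also expected to be the more stable C5 epimer.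

Step 16
Reactants: 22 (3R,3aR,8aR)-3-hydroxy-6,8a-dimethyl-3-(propan-2-yl)-2,3,3a,5,8,8a-hexahydroazulen-4(1H)-one
Product: 23 (3R,3aS,4S,8aR)-6,8a-dimethyl-3-(propan-2-yl)-1,2,3,3a,4,5,8,8a-octahydroazulene-3,4-diol
Conditions: Me4NBH(OAc)3 (5 equiv), MeCN–AcOH (1:1), −30 → −10 °C
Reagents that add atoms: none
Why: Evans–Saksena reduction: ligand exchange binds boron to the C4 oxygen, and intramolecular hydride delivery to the β face of C6 should give the 6α (equatorial) carbinol anti to the C4 hydroxyl.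

Step 17
Reactants: 23 (3R,3aS,4S,8aR)-6,8a-dimethyl-3-(propan-2-yl)-1,2,3,3a,4,5,8,8a-octahydroazulene-3,4-diol; 24 (2E)-3-[4-(acetyloxy)phenyl]prop-2-enoic acid
Product: 25 (3R,3aS,4S,8aR)-3-hydroxy-6,8a-dimethyl-3-(propan-2-yl)-1,2,3,3a,4,5,8,8a-octahydroazulen-4-yl (2E)-3-[4-(acetyloxy)phenyl]prop-2-enoate
Conditions: EDC·HCl (2 equiv), DMAP, CH2Cl2, rt
Reagents that add atoms: none
Why: Steglich esterification should acylate only the secondary C6 hydroxyl (the tertiary C4 hydroxyl is inert) with retention at C6; the phenol is masked as its acetate to prevent self-acylation.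

Step 18
Reactants: 25 (3R,3aS,4S,8aR)-3-hydroxy-6,8a-dimethyl-3-(propan-2-yl)-1,2,3,3a,4,5,8,8a-octahydroazulen-4-yl (2E)-3-[4-(acetyloxy)phenyl]prop-2-enoate
Product: 26 (3R,3aS,4S,8aR)-3-hydroxy-6,8a-dimethyl-3-(propan-2-yl)-1,2,3,3a,4,5,8,8a-octahydroazulen-4-yl (2E)-3-(4-hydroxyphenyl)prop-2-enoate
Conditions: NH4OAc, MeOH–H2O (4:1), rt
Reagents that add atoms: none
Why: Selective solvolysis of the aryl acetate, far more electrophilic than the hindered secondary cinnamate ester, should release the phenol without touching the enoate or any stereocentre.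

**Compound list**

1 | prop-2-yn-1-ol | C#CCO | starting material
2 | isopropylmagnesium chloride | CC(C)[Mg]Cl | starting material
3 | 3-methyl-2-methylidenebutan-1-ol | CC(C)C(=C)CO | intermediate
4 | [(2R)-2-(propan-2-yl)oxiran-2-yl]methanol | OC[C@]1(C(C)C)CO1 | intermediate
5 | (2-methylprop-2-en-1-yl)magnesium chloride | CC(=C)C[Mg]Cl | starting material
6 | (2R)-5-methyl-2-(propan-2-yl)hex-5-ene-1,2-diol | OC[C@](O)(C(C)C)CCC(C)=C | intermediate
7 | (2R)-5-methyl-2-(propan-2-yl)-1,2-bis[(triethylsilyl)oxy]hex-5-ene | CC[Si](CC)(CC)OC[C@](O[Si](CC)(CC)CC)(C(C)C)CCC(C)=C | intermediate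
8 | (2R)-5-methyl-2-(propan-2-yl)-2-[(triethylsilyl)oxy]hex-5-enal | O=C[C@](O[Si](CC)(CC)CC)(C(C)C)CCC(C)=C | intermediate
9 | (1S,2R)-5-methylidene-2-(propan-2-yl)-2-[(triethylsilyl)oxy]cyclohexan-1-ol (hydroxyl trans to silyloxy) | C=C1CC[C@@](O[Si](CC)(CC)CC)(C(C)C)[C@@H](O)C1 | intermediate
10 | (1S,2R)-5-methylidene-2-(propan-2-yl)-2-[(triethylsilyl)oxy]cyclohexyl (2E)-2-[2-(4-methylbenzenesulfonyl)hydrazinylidene]acetate | C=C1CC[C@@](O[Si](CC)(CC)CC)(C(C)C)[C@@H](OC(=O)/C=N/NS(=O)(=O)c2ccc(C)cc2)C1 | intermediate (not isolated)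
11 | (1S,2R)-5-methylidene-2-(propan-2-yl)-2-[(triethylsilyl)oxy]cyclohexyl 2-diazoacetate | C=C1CC[C@@](O[Si](CC)(CC)CC)(C(C)C)[C@@H](OC(=O)C=[N+]=[N-])C1 | intermediate
12 | 9-(propan-2-yl)-9-[(triethylsilyl)oxy]-2-oxatricyclo[4.3.1.0(4,6)]decan-3-one (lactone C6–O–C8(=O)–C9; cyclopropane C1–C9–C10 spiro at C1; C8 cis to C5) | O=C1O[C@H]2C[C@]3(C[C@@H]13)CC[C@@]2(O[Si](CC)(CC)CC)C(C)C | intermediate
13 | 1-[(1R,3R,5S,6R)-5-hydroxy-6-(propan-2-yl)-6-[(triethylsilyl)oxy]spiro[2.5]octan-1-yl]ethan-1-one (acetyl cis to C5) | CC(=O)[C@@H]1C[C@]12C[C@H](O)[C@](O[Si](CC)(CC)CC)(C(C)C)CC2 | intermediate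
14 | (1S,3R,5S,6R)-1-(prop-1-en-2-yl)-6-(propan-2-yl)-6-[(triethylsilyl)oxy]spiro[2.5]octan-5-ol (isopropenyl cis to C5) | CC(=C)[C@@H]1C[C@]12C[C@H](O)[C@](O[Si](CC)(CC)CC)(C(C)C)CC2 | intermediate
15 | (1S,3R,6R)-1-(prop-1-en-2-yl)-6-(propan-2-yl)-6-[(triethylsilyl)oxy]spiro[2.5]octan-5-one | CC(=C)[C@@H]1C[C@]12CC(=O)[C@](O[Si](CC)(CC)CC)(C(C)C)CC2 | intermediate
16 | 4-(trifluoroacetyl) derivative of 15 (C5 epimers/enol) | CC(=C)[C@@H]1C[C@]12C(C(=O)C(F)(F)F)C(=O)[C@](O[Si](CC)(CC)CC)(C(C)C)CC2 | intermediate (not isolated)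
17 | (1S,3S,6R)-4-diazo-1-(prop-1-en-2-yl)-6-(propan-2-yl)-6-[(triethylsilyl)oxy]spiro[2.5]octan-5-one (isopropenyl cis to the diazo carbon C5) | [N-]=[N+]=C1C(=O)[C@](O[Si](CC)(CC)CC)(C(C)C)CC[C@@]12C[C@H]2C(C)=C | intermediate
18 | [5-(propan-2-yl)-1-(prop-1-en-2-yl)-5-[(triethylsilyl)oxy]spiro[2.4]heptan-4-ylidene]methanone (ketene C5=C6=O) | O=C=C1[C@](O[Si](CC)(CC)CC)(C(C)C)CC[C@@]12C[C@H]2C(C)=C | intermediate (not isolated)
19 | (3R)-6-methyl-3-(propan-2-yl)-3-[(triethylsilyl)oxy]-2,3,5,8-tetrahydroazulen-4(1H)-one | CC1=CCC2=C([C@](O[Si](CC)(CC)CC)(C(C)C)CC2)C(=O)C1 | intermediate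
20 | (3R)-3-hydroxy-6-methyl-3-(propan-2-yl)-2,3,5,8-tetrahydroazulen-4(1H)-one | CC1=CCC2=C([C@](O)(C(C)C)CC2)C(=O)C1 | intermediate
21 | bis(bromomagnesium) C4-alkoxide/C5=C6 enolate of 22 | CC1=CC[C@@]2(C)CC[C@@](O[Mg]Br)(C(C)C)C2=C(O[Mg]Br)C1 | intermediate (not isolated)
22 | (3R,3aR,8aR)-3-hydroxy-6,8a-dimethyl-3-(propan-2-yl)-2,3,3a,5,8,8a-hexahydroazulen-4(1H)-one (trans-fused) | CC1=CC[C@@]2(C)CC[C@@](O)(C(C)C)[C@@H]2C(=O)C1 | intermediate
23 | (3R,3aS,4S,8aR)-6,8a-dimethyl-3-(propan-2-yl)-1,2,3,3a,4,5,8,8a-octahydroazulene-3,4-diol | CC1=CC[C@@]2(C)CC[C@@](O)(C(C)C)[C@@H]2[C@@H](O)C1 | intermediate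
24 | (2E)-3-[4-(acetyloxy)phenyl]prop-2-enoic acid | CC(=O)Oc1ccc(/C=C/C(=O)O)cc1 | starting material
25 | (3R,3aS,4S,8aR)-3-hydroxy-6,8a-dimethyl-3-(propan-2-yl)-1,2,3,3a,4,5,8,8a-octahydroazulen-4-yl (2E)-3-[4-(acetyloxy)phenyl]prop-2-enoate | CC1=CC[C@@]2(C)CC[C@@](O)(C(C)C)[C@@H]2[C@@H](OC(=O)/C=C/c2ccc(OC(C)=O)cc2)C1 | intermediate
26 | (3R,3aS,4S,8aR)-3-hydroxy-6,8a-dimethyl-3-(propan-2-yl)-1,2,3,3a,4,5,8,8a-octahydroazulen-4-yl (2E)-3-(4-hydroxyphenyl)prop-2-enoate | CC1=CC[C@@]2(C)CC[C@@](O)(C(C)C)[C@@H]2[C@@H](OC(=O)/C=C/c2ccc(O)cc2)C1 | target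

**Step count.** Total 18 steps; longest linear sequence 18 steps (1 → 26).

**Steps most likely to fail**

Step 13 (key cascade). The excited diazo ketone or carbene may be diverted (cyclopropylcarbene ring expansion, slow intramolecular pyrazoline formation on storage of 17). The ketene may also be lost to dimerisation or adventitious water before the sigmatropic shift, and the dienone may degrade on prolonged irradiation. The fallback uncouples nitrogen loss from the Cope step. Compound 17 would be photolysed in THF–H2O so that the ketene is trapped by water as the ring-contracted acid F1 (classical Wolff ring contraction). 1-Chloro-N,N,2-trimethylprop-1-en-1-amine would convert it into the acid chloride F2. Et3N in PhMe at 80 °C would then regenerate ketene 18 by dehydrochlorination in the dark, where the [3,3] shift can be driven thermally; the route is rejoined at 19.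

Step 15. Addition to the tetrasubstituted enone may be sluggish or go 1,2. Above all, the enolate 21 may be protonated from the β face (syn to O4, anti to isopropyl), giving the cis-fused C5 epimer. The C6 facial selectivity of step 16 depends on this centre. The fallback replaces kinetic protonation by equilibration. The cis-fused ketol F3 would be silylated at O4 (Et3SiOTf, 2,6-lutidine; dilute aqueous acid to hydrolyse any enol silane) to give its triethylsilyl ether F4, which excludes retro-aldol cleavage. KOt-Bu in THF/t-BuOH would then equilibrate C5 through the enolates while the alkene is held as the extended potassium dienolate. Inverse quench into AcOH at −78 °C (kinetic protonation at C7) would return the β,γ-unsaturated trans-fused silyl ether F5, and HF·pyridine would rejoin the route at 22.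

Step 8. The axial copper carbenoid may fail to reach the exocyclic alkene through the bridged transition state and be consumed by C–H insertion or carbene dimerisation. The fallback drops the lactone tether. Alcohol 9 would be treated with Et2Zn and CHI3 (gem-dizinc carbenoid, alkoxide-directed Simmons–Smith-type cyclopropanation), which should give the cyclopropylzinc iodide F6 with zinc cis to C5 through coordination to the C6 zinc alkoxide. Negishi coupling in the same flask with 2-bromopropene and Pd(PPh3)4 would then give 14 directly, bypassing 11–13.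

**Further compounds**

F1 | step 13 | 5-(propan-2-yl)-1-(prop-1-en-2-yl)-5-[(triethylsilyl)oxy]spiro[2.4]heptane-4-carboxylic acid (C4 epimers) | OC(=O)C1[C@](O[Si](CC)(CC)CC)(C(C)C)CC[C@@]12C[C@H]2C(C)=C
F2 | step 13 | 5-(propan-2-yl)-1-(prop-1-en-2-yl)-5-[(triethylsilyl)oxy]spiro[2.4]heptane-4-carbonyl chloride | ClC(=O)C1[C@](O[Si](CC)(CC)CC)(C(C)C)CC[C@@]12C[C@H]2C(C)=C
F3 | step 15 | (3R,3aS,8aR)-3-hydroxy-6,8a-dimethyl-3-(propan-2-yl)-2,3,3a,5,8,8a-hexahydroazulen-4(1H)-one (cis-fused C5 epimer of 22) | CC1=CC[C@@]2(C)CC[C@@](O)(C(C)C)[C@H]2C(=O)C1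
F4 | step 15 | (3R,3aS,8aR)-6,8a-dimethyl-3-(propan-2-yl)-3-[(triethylsilyl)oxy]-2,3,3a,5,8,8a-hexahydroazulen-4(1H)-one | CC1=CC[C@@]2(C)CC[C@@](O[Si](CC)(CC)CC)(C(C)C)[C@H]2C(=O)C1
F5 | step 15 | (3R,3aR,8aR)-6,8a-dimethyl-3-(propan-2-yl)-3-[(triethylsilyl)oxy]-2,3,3a,5,8,8a-hexahydroazulen-4(1H)-one | CC1=CC[C@@]2(C)CC[C@@](O[Si](CC)(CC)CC)(C(C)C)[C@@H]2C(=O)C1
F6 | step 8 | [5-hydroxy-6-(propan-2-yl)-6-[(triethylsilyl)oxy]spiro[2.5]octan-1-yl]zinc iodide (zinc cis to C5) | I[Zn][C@@H]1C[C@]12C[C@H](O)[C@](O[Si](CC)(CC)CC)(C(C)C)CC2
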